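**Retrosynthetic overview**

- Target 14 is the (R)-isoflavanone. The last two steps only unmask phenols (two silyl ethers, one benzyl ether) in the protected isoflavanone 12.
- Rings A and B are bought as arenes. Ring C is the only ring made and closes last, through the C2–C3 bond: the dirhodium carbene from diazo ketone 11 inserts into a C–H bond of the ring A methoxy group ortho to the ketone, so that this methyl carbon becomes C2 and C3 is set.
- Enabling feature: C2 is a CH2 bonded only to O1 and C3, and O1 sits on C8a, ortho to the C4 carbonyl. C3 is flanked by the C4 ketone (acceptor) and ring B (donor). C2 can therefore be carried as an aryl methyl ether and C3 as a donor/acceptor carbene, held 1,6 to each other across C4–C4a–C8a–O1.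
- 11 comes from deoxybenzoin 9 (bis-silylation, diazo transfer). 9 comes from Houben–Hoesch acylation of the symmetric 2,5-dimethoxyresorcinol 7 (one kind of ring C–H) with arylacetonitrile 4.
- 7 comes from 2,6-dibromo-4-methoxyphenol 5 (methylation, double hydroxylation). 4 comes from 3-hydroxy-4,5-dimethoxybenzaldehyde 1 (benzylation, Van Leusen homologation).

Key step: step 8

Assumption: the sense of induction of the chiral dirhodium catalyst cannot be assigned with certainty in advance, so the route is written with the S-configured catalyst, and its mirror-image complex would be used instead should it deliver the (S)-product.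

**Route**

Step 1
Reactants: 1 3-hydroxy-4,5-dimethoxybenzaldehyde
Product: 2 3-(benzyloxy)-4,5-dimethoxybenzaldehyde
Conditions: BnBr, K2CO3, DMF, 60 °C
Reagents that add atoms: benzyl bromide, BrCc1ccccc1
Why: Williamson ether synthesis; the phenoxide formed with K2CO3 is alkylated by benzyl bromide, and the benzyl ether should survive every later step until the final hydrogenolysis.

Step 2
Reactants: 2 3-(benzyloxy)-4,5-dimethoxybenzaldehyde
Product: 4 2-[3-(benzyloxy)-4,5-dimethoxyphenyl]acetonitrile, via N-(1-tosylalkenyl)formamide 3 (not isolated)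
Conditions: TosMIC, t-BuOK, DME, −40 °C; then MeOH, reflux
Reagents that add atoms: p-toluenesulfonylmethyl isocyanide (TosMIC), Cc1ccc(cc1)S(=O)(=O)C[N+]#[C-]
Why: Van Leusen reductive cyanation; the TosMIC anion adds to the aldehyde, the oxazoline opens to the N-(1-tosylalkenyl)formamide, and methanolysis of the formyl group, loss of sulfinate and tautomerisation of the ketenimine should give the one-carbon-homologated arylacetonitrile.

Step 3
Reactants: 5 2,6-dibromo-4-methoxyphenol
Product: 6 1,3-dibromo-2,5-dimethoxybenzene
Conditions: MeI, K2CO3, acetone, reflux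
Reagents that add atoms: iodomethane, CI
Why: Williamson ether synthesis on an acidic 2,6-dibromophenol; this O-methylation fixes the future 6-methoxy group between the two bromine atoms.

Step 4
Reactants: 6 1,3-dibromo-2,5-dimethoxybenzene
Product: 7 2,5-dimethoxybenzene-1,3-diol
Conditions: Pd2(dba)3 (2 mol %), tBuXPhos (8 mol %), KOH, 1,4-dioxane/H2O, 100 °C, argon; then aq. HCl
Reagents that add atoms: potassium hydroxide, [K+].[OH-]
Why: Palladium-catalysed C–O cross-coupling of aryl bromides with hydroxide (zerovalent palladium with a bulky biaryl phosphine) should replace both bromine atoms by hydroxyl groups and give the symmetric resorcinol.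

Step 5
Reactants: 7 2,5-dimethoxybenzene-1,3-diol; 4 2-[3-(benzyloxy)-4,5-dimethoxyphenyl]acetonitrile
Product: 9 2-[3-(benzyloxy)-4,5-dimethoxyphenyl]-1-(2,4-dihydroxy-3,6-dimethoxyphenyl)ethan-1-one, via ketiminium chloride 8 (not isolated)
Conditions: ZnCl2, HCl (g), Et2O, 0 °C; then H2O, 90 °C
Reagents that add atoms: water, O
Why: Houben–Hoesch acylation; the nitrilium species from 4, HCl and ZnCl2 attacks the resorcinol at its only kind of ring C–H (ortho to one hydroxyl, para to the other), the ketiminium salt blocks a second acylation and is hydrolysed to the ketone in hot water.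

Step 6
Reactants: 9 2-[3-(benzyloxy)-4,5-dimethoxyphenyl]-1-(2,4-dihydroxy-3,6-dimethoxyphenyl)ethan-1-one
Product: 10 2-[3-(benzyloxy)-4,5-dimethoxyphenyl]-1-{3,6-dimethoxy-2,4-bis[(triisopropylsilyl)oxy]phenyl}ethan-1-one
Conditions: TIPSOTf (2.6 equiv), 2,6-lutidine, CH2Cl2, 0 °C to rt; dilute aq. HCl wash
Reagents that add atoms: triisopropylsilyl trifluoromethanesulfonate, CC(C)[Si](OS(=O)(=O)C(F)(F)F)(C(C)C)C(C)C
Why: Silyl ether formation with a silyl triflate and a hindered weak base should cap both phenols, including the chelated one next to the ketone, with groups that have neither an O–H bond nor a C–H bond α to oxygen; any silyl enol ether formed is hydrolysed in the acid wash.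

Step 7
Reactants: 10 2-[3-(benzyloxy)-4,5-dimethoxyphenyl]-1-{3,6-dimethoxy-2,4-bis[(triisopropylsilyl)oxy]phenyl}ethan-1-one
Product: 11 2-[3-(benzyloxy)-4,5-dimethoxyphenyl]-2-diazo-1-{3,6-dimethoxy-2,4-bis[(triisopropylsilyl)oxy]phenyl}ethan-1-one
Conditions: p-ABSA, DBU, MeCN (dry), 0 °C to rt
Reagents that add atoms: 4-acetamidobenzenesulfonyl azide (p-ABSA), CC(=O)Nc1ccc(cc1)S(=O)(=O)N=[N+]=[N-]
Why: Regitz diazo transfer; the methylene group, acidified by the ketone and by ring B, is deprotonated by DBU and takes up two nitrogen atoms of the sulfonyl azide to give the α-aryl-α-diazo ketone.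

Step 8
Reactants: 11 2-[3-(benzyloxy)-4,5-dimethoxyphenyl]-2-diazo-1-{3,6-dimethoxy-2,4-bis[(triisopropylsilyl)oxy]phenyl}ethan-1-one
Product: 12 (3R)-3-[3-(benzyloxy)-4,5-dimethoxyphenyl]-6-methoxy-5,7-bis[(triisopropylsilyl)oxy]-2,3-dihydro-4H-chromen-4-one
Conditions: Rh2(S-PTAD)4 (dirhodium tetrakis[(S)-(1-adamantyl)(N-phthalimido)acetate], divalent rhodium, 1 mol %), PhCF3, 4 Å MS, rt, slow addition of 11
Reagents that add atoms: none
Why: Proposed new method: loss of dinitrogen from 11 at the dirhodium tetracarboxylate gives a donor/acceptor rhodium carbene at C3 (ring B as donor, the C4 aroyl group as acceptor) that inserts into a C–H bond of the ring A methoxy group ortho to the ketone through a concerted, asynchronous, hydride-shift-like three-centre transition state, so that the methyl carbon becomes C2 and the C2–C3 bond forms as the catalyst is released. The closest known reaction types are the dirhodium-catalysed intramolecular C–H insertion of 2-alkoxyphenyl α-diazo ketones to chroman-4-ones, the cyclisation of α-aryl-α-diazo ketones to α-aryl cyclopentanones and the insertion of aryldiazoacetate carbenes into C–H bonds of methyl ethers; what lacks direct precedent is their union in an enantioselective 1,6-insertion of an aryl(aroyl)carbene into an aryl methyl ether. Ring C closes by 1,6-insertion through a six-membered chair-like array C3–C4–C4a–C8a–O1–C2, in which the lone pair of O1 stabilises the positive charge that builds up on C2. The only new stereocentre, C3, is under catalyst control: the phthalimido walls of the chiral dirhodium complex shield one face of the planar carbene, so that the C–H bond is delivered to the open face and the new C3–H and C3–C2 bonds form on the same side, which should give the (R) configuration with the proper antipode of the catalyst. The step needs chemoselectivity for this one C–H bond over oxonium ylide formation, Wolff rearrangement and carbene dimerisation, and the substrate secures it because the methoxy group is the only sp3 C–H donor that can reach C3 (the other ortho oxygen carries a triisopropylsilyl group without α-hydrogens, while the 6-methoxy group and the ring B ethers are geometrically out of reach), because the two ortho substituents twist the aroyl group out of the plane of ring A and hold the carbene over the methoxy group, because a donor/acceptor carbene is too weakly electrophilic to favour ylide or Wolff pathways, and because slow addition keeps the diazo concentration low.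

Step 9
Reactants: 12 (3R)-3-[3-(benzyloxy)-4,5-dimethoxyphenyl]-6-methoxy-5,7-bis[(triisopropylsilyl)oxy]-2,3-dihydro-4H-chromen-4-one
Product: 13 (3R)-3-[3-(benzyloxy)-4,5-dimethoxyphenyl]-5,7-dihydroxy-6-methoxy-2,3-dihydro-4H-chromen-4-one
Conditions: Et3N·3HF, THF, rt
Reagents that add atoms: none
Why: Fluoride-mediated cleavage of aryl silyl ethers under weakly acidic conditions, in which the enolisable C3 stereocentre should not epimerise and the benzyl ether stays intact.

Step 10
Reactants: 13 (3R)-3-[3-(benzyloxy)-4,5-dimethoxyphenyl]-5,7-dihydroxy-6-methoxy-2,3-dihydro-4H-chromen-4-one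
Product: 14 (3R)-5,7-dihydroxy-3-(3-hydroxy-4,5-dimethoxyphenyl)-6-methoxy-2,3-dihydro-4H-chromen-4-one
Conditions: H2 (1 atm), Pd/C, EtOAc, rt
Reagents that add atoms: none
Why: Hydrogenolysis of the benzyl ether over Pd/C in a neutral solvent at ambient temperature should free the last phenol without touching the aryl ketone or the C3 stereocentre.

**Compound list**

1 | 3-hydroxy-4,5-dimethoxybenzaldehyde | COc1cc(C=O)cc(O)c1OC | starting material
2 | 3-(benzyloxy)-4,5-dimethoxybenzaldehyde | COc1cc(C=O)cc(OCc2ccccc2)c1OC | intermediate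
3 | N-{2-[3-(benzyloxy)-4,5-dimethoxyphenyl]-1-[(4-methylphenyl)sulfonyl]ethenyl}formamide (potassium salt in the flask, alkene geometry not defined, not isolated) | COc1cc(C=C(NC=O)S(=O)(=O)c2ccc(C)cc2)cc(OCc2ccccc2)c1OC | intermediate
4 | 2-[3-(benzyloxy)-4,5-dimethoxyphenyl]acetonitrile | COc1cc(CC#N)cc(OCc2ccccc2)c1OC | intermediate
5 | 2,6-dibromo-4-methoxyphenol | COc1cc(Br)c(O)c(Br)c1 | starting material
6 | 1,3-dibromo-2,5-dimethoxybenzene | COc1cc(Br)c(OC)c(Br)c1 | intermediate
7 | 2,5-dimethoxybenzene-1,3-diol | COc1cc(O)c(OC)c(O)c1 | intermediate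
8 | 2-[3-(benzyloxy)-4,5-dimethoxyphenyl]-1-(2,4-dihydroxy-3,6-dimethoxyphenyl)ethan-1-iminium chloride (not isolated) | COc1cc(CC(=[NH2+])c2c(O)c(OC)c(O)cc2OC)cc(OCc2ccccc2)c1OC.[Cl-] | intermediate
9 | 2-[3-(benzyloxy)-4,5-dimethoxyphenyl]-1-(2,4-dihydroxy-3,6-dimethoxyphenyl)ethan-1-one | COc1cc(CC(=O)c2c(O)c(OC)c(O)cc2OC)cc(OCc2ccccc2)c1OC | intermediate
10 | 2-[3-(benzyloxy)-4,5-dimethoxyphenyl]-1-{3,6-dimethoxy-2,4-bis[(triisopropylsilyl)oxy]phenyl}ethan-1-one | COc1cc(CC(=O)c2c(O[Si](C(C)C)(C(C)C)C(C)C)c(OC)c(O[Si](C(C)C)(C(C)C)C(C)C)cc2OC)cc(OCc2ccccc2)c1OC | intermediate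
11 | 2-[3-(benzyloxy)-4,5-dimethoxyphenyl]-2-diazo-1-{3,6-dimethoxy-2,4-bis[(triisopropylsilyl)oxy]phenyl}ethan-1-one | COc1cc(C(=[N+]=[N-])C(=O)c2c(O[Si](C(C)C)(C(C)C)C(C)C)c(OC)c(O[Si](C(C)C)(C(C)C)C(C)C)cc2OC)cc(OCc2ccccc2)c1OC | intermediate
12 | (3R)-3-[3-(benzyloxy)-4,5-dimethoxyphenyl]-6-methoxy-5,7-bis[(triisopropylsilyl)oxy]-2,3-dihydro-4H-chromen-4-one | COc1cc([C@@H]2COc3cc(O[Si](C(C)C)(C(C)C)C(C)C)c(OC)c(O[Si](C(C)C)(C(C)C)C(C)C)c3C2=O)cc(OCc2ccccc2)c1OC | intermediate
13 | (3R)-3-[3-(benzyloxy)-4,5-dimethoxyphenyl]-5,7-dihydroxy-6-methoxy-2,3-dihydro-4H-chromen-4-one | COc1cc([C@@H]2COc3cc(O)c(OC)c(O)c3C2=O)cc(OCc2ccccc2)c1OC | intermediate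
14 | (3R)-5,7-dihydroxy-3-(3-hydroxy-4,5-dimethoxyphenyl)-6-methoxy-2,3-dihydro-4H-chromen-4-one | COc1cc([C@@H]2COc3cc(O)c(OC)c(O)c3C2=O)cc(O)c1OC | target

**Step count**

Total steps: 10. Longest linear sequence: 8 steps (5 → 14 through steps 3–10; equally 1 → 14 through steps 1, 2, 5–10).

**Steps most likely to fail**

1. Step 8 (proposed new method). The process at risk is weak enantiofacial discrimination at the rhodium carbene: the insertion creates its only stereocentre at the carbene carbon, and the small methyl group offers the catalyst little to differentiate. Part of the carbene may also drain into oxonium ylide formation at the ether oxygen. The fallback uses known chemistry, sets out from 12 obtained in insufficient enantiomeric purity, and returns to 12. Asymmetric transfer hydrogenation under dynamic kinetic resolution (RuCl[(R,R)-TsDPEN](p-cymene), divalent ruthenium, HCO2H/Et3N 5:2, EtOAc, 40 °C) should epimerise C3 through the enol while reducing only the matched enantiomer. By analogy with aryl alkyl ketones this antipode of the catalyst should give the cis-alcohol (3R,4R)-3-[3-(benzyloxy)-4,5-dimethoxyphenyl]-6-methoxy-5,7-bis[(triisopropylsilyl)oxy]chroman-4-ol F1, so both enantiomers of 12 are funnelled into one configuration. Buffered Dess–Martin oxidation (NaHCO3, CH2Cl2, 0 °C) of the C4 alcohol should then return (R)-12 without touching C3.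

2. Step 7. The process at risk is enolate-triggered loss or O-to-O migration of the triisopropylsilyl group ortho to the ketone, or sluggish diazo transfer at the crowded methylene. The fallback sets out from 10 and returns to 11 without any enolate. Oxidation of the benzylic methylene (SeO2, 1,4-dioxane, 90 °C) should give 1-[3-(benzyloxy)-4,5-dimethoxyphenyl]-2-{3,6-dimethoxy-2,4-bis[(triisopropylsilyl)oxy]phenyl}ethane-1,2-dione F2. Condensation with tosylhydrazide (THF, 50 °C) should occur at the unhindered carbonyl next to ring B, since the other carbonyl is flanked by two ortho substituents, and give N'-{1-[3-(benzyloxy)-4,5-dimethoxyphenyl]-2-{3,6-dimethoxy-2,4-bis[(triisopropylsilyl)oxy]phenyl}-2-oxoethylidene}-4-methylbenzenesulfonohydrazide F3. Bamford–Stevens elimination of sulfinate (Et3N, CH2Cl2, rt) then gives 11.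

3. Step 4. The process at risk is an incomplete second C–O coupling on the phenoxide formed after the first, with protodebromination and air oxidation of the very electron-rich product. The fallback sets out from 6 and returns to 7. Double Miyaura borylation (B2pin2, PdCl2(dppf), divalent palladium precatalyst, KOAc, 1,4-dioxane, 90 °C) should give 2,2'-(2,5-dimethoxy-1,3-phenylene)bis(4,4,5,5-tetramethyl-1,3,2-dioxaborolane) F4. Oxidation of both C–B bonds (NaBO3, THF/H2O, rt, argon) then gives 7.

**Further compounds**

F1 | step 8 | (3R,4R)-3-[3-(benzyloxy)-4,5-dimethoxyphenyl]-6-methoxy-5,7-bis[(triisopropylsilyl)oxy]chroman-4-ol | COc1cc([C@@H]2COc3cc(O[Si](C(C)C)(C(C)C)C(C)C)c(OC)c(O[Si](C(C)C)(C(C)C)C(C)C)c3[C@@H]2O)cc(OCc2ccccc2)c1OC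
F2 | step 7 | 1-[3-(benzyloxy)-4,5-dimethoxyphenyl]-2-{3,6-dimethoxy-2,4-bis[(triisopropylsilyl)oxy]phenyl}ethane-1,2-dione | COc1cc(C(=O)C(=O)c2c(O[Si](C(C)C)(C(C)C)C(C)C)c(OC)c(O[Si](C(C)C)(C(C)C)C(C)C)cc2OC)cc(OCc2ccccc2)c1OC
F3 | step 7 | N'-{1-[3-(benzyloxy)-4,5-dimethoxyphenyl]-2-{3,6-dimethoxy-2,4-bis[(triisopropylsilyl)oxy]phenyl}-2-oxoethylidene}-4-methylbenzenesulfonohydrazide | COc1cc(C(=NNS(=O)(=O)c2ccc(C)cc2)C(=O)c2c(O[Si](C(C)C)(C(C)C)C(C)C)c(OC)c(O[Si](C(C)C)(C(C)C)C(C)C)cc2OC)cc(OCc2ccccc2)c1OC
F4 | step 4 | 2,2'-(2,5-dimethoxy-1,3-phenylene)bis(4,4,5,5-tetramethyl-1,3,2-dioxaborolane) | COc1cc(B2OC(C)(C)C(C)(C)O2)c(OC)c(B2OC(C)(C)C(C)(C)O2)c1
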